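**Retrosynthetic overview**

1. Target 20 ⇐ silyl ether 19 ⇐ epoxy acid 18: transannular C12–O bond formation. The carboxylate opens the 11,12-epoxide at C12 with inversion and the epoxide oxygen becomes the C11 acetate; this closes the seven-membered lactone last.
2. 18 ⇐ ynal 15: nickel-catalysed reductive alkyne–aldehyde macrocyclization (C3–C4 bond, 4E olefin, C3 carbinol); this closes the 14-membered carbocycle first.
3. 15 ⇐ enal 13 + trimethyl phosphonoacetate: organocatalytic Michael addition sets C1; a later Horner–Wadsworth–Emmons step gives the acrylate.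
4. 13 ⇐ ester 9 (Shi epoxidation sets C11 and C12, then reduction/Wittig); 9 ⇐ Johnson–Claisen rearrangement (11E olefin) ⇐ nerol + propynyl Grignard (7Z olefin and the alkyne).
5. Ring order: 14-membered carbocycle (step 9), then seven-membered lactone (step 11).

Assumption: intermediates carry cembranoid numbering (ring C1–C14, C1 bears the acrylate carbons C15–C17, methyls on C4, C8 and C12), and 15 and 16 are used as mixtures of epimers at the phosphonate-bearing carbon, which becomes sp2 in step 10.

**Route**

Step 1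
Reactants: 1 nerol
Product: 2 neryl bromide
Conditions: PBr3 (0.4 equiv), Et2O, −10 °C
Reagents that add atoms: phosphorus tribromide, `BrP(Br)Br`
Why: Classical PBr3 bromination of a primary allylic alcohol (SN2 on the phosphite ester) gives the allylic bromide without erosion of the 2Z olefin at low temperature; the crude bromide is used at once.

Step 2
Reactants: 2 neryl bromide; 3 1-propynylmagnesium bromide
Product: 4 (5Z)-6,10-dimethylundeca-5,9-dien-2-yne
Conditions: CuI (10 mol%), THF, −20 °C to rt
Reagents that add atoms: none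
Why: Copper-catalysed SN2 cross-coupling of an alkynyl Grignard reagent with a primary allylic bromide forms the C5–C6 bond of the skipped (1,4-) enyne at the unsubstituted terminus and keeps the Z olefin that becomes C7=C8.

Step 3
Reactants: 4 (5Z)-6,10-dimethylundeca-5,9-dien-2-yne
Product: 5 rac-2,2-dimethyl-3-[(3Z)-3-methyloct-3-en-6-yn-1-yl]oxirane
Conditions: mCPBA (1.0 equiv), CH2Cl2, −20 °C
Reagents that add atoms: 3-chloroperoxybenzoic acid, `OOC(=O)c1cccc(Cl)c1`
Why: Prilezhaev epoxidation is selective for the terminal dimethyl-substituted olefin because the internal Z olefin is inductively deactivated by its propargylic substituent and is more hindered; the alkyne does not react and the racemic stereocentre is erased in step 5.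

Step 4
Reactants: 5 rac-2,2-dimethyl-3-[(3Z)-3-methyloct-3-en-6-yn-1-yl]oxirane
Product: 6 rac-(6Z)-2,6-dimethylundeca-1,6-dien-9-yn-3-ol
Conditions: Al(OiPr)3 (0.3 equiv), toluene, 110 °C
Reagents that add atoms: none
Why: Aluminium isopropoxide-promoted isomerization of an epoxide to an allylic alcohol (syn β-elimination through a six-membered transition state with removal of a methyl hydrogen) gives the 2-methylallylic secondary alcohol needed for the Claisen step.

Step 5
Reactants: 6 rac-(6Z)-2,6-dimethylundeca-1,6-dien-9-yn-3-ol; 7 triethyl orthoacetate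
Product: 9 ethyl (4E,8Z)-4,8-dimethyltrideca-4,8-dien-11-ynoate, via mixed ketene acetal 8 (not isolated)
Conditions: MeC(OEt)3 (5 equiv), EtCO2H (5 mol%), 140 °C, EtOH distilled off
Reagents that add atoms: none
Why: Johnson–Claisen (orthoester Claisen) rearrangement through a chair transition state with the chain pseudo-equatorial forms the C13–C14 bond and the trisubstituted E olefin (the later C11=C12) with at least 95:5 selectivity.

Step 6
Reactants: 9 ethyl (4E,8Z)-4,8-dimethyltrideca-4,8-dien-11-ynoate
Product: 10 ethyl 3-[(2R,3R)-2-methyl-3-[(3Z)-3-methyloct-3-en-6-yn-1-yl]oxiran-2-yl]propanoate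
Conditions: D-fructose-derived Shi ketone (30 mol%), KHSO5 (Oxone, 1.2 equiv), K2CO3, Bu4NHSO4 (cat.), MeCN–dimethoxymethane–aq. buffer pH 10.5, 0 °C
Reagents that add atoms: potassium peroxymonosulfate, `[K+].[O-]S(=O)(=O)OO`
Why: Shi asymmetric epoxidation: the dioxirane of the D-fructose-derived ketone transfers oxygen through a spiro transition state to one face of the E-trisubstituted olefin and sets C11 and C12 as 11R,12R, while the Z olefin (larger group cis to the allylic CH2, propargylic deactivation) and the alkyne are left.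

Step 7
Reactants: 10 ethyl 3-[(2R,3R)-2-methyl-3-[(3Z)-3-methyloct-3-en-6-yn-1-yl]oxiran-2-yl]propanoate; 11 (triphenylphosphoranylidene)acetaldehyde
Product: 13 (2E)-5-[(2R,3R)-2-methyl-3-[(3Z)-3-methyloct-3-en-6-yn-1-yl]oxiran-2-yl]pent-2-enal, via epoxy aldehyde 12 (not isolated)
Conditions: iBu2AlH (1.1 equiv), CH2Cl2, −78 °C, aqueous work-up; crude 12, then 11, toluene, 80 °C
Reagents that add atoms: none
Why: Half-reduction of the ester with iBu2AlH at −78 °C through the stable aluminium hemiacetal, then Wittig olefination of the crude aldehyde with the stabilised formyl ylide, gives the 2E enal without touching the epoxide.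

Step 8
Reactants: 13 (2E)-5-[(2R,3R)-2-methyl-3-[(3Z)-3-methyloct-3-en-6-yn-1-yl]oxiran-2-yl]pent-2-enal; 14 trimethyl phosphonoacetate
Product: 15 methyl (3S)-2-(dimethoxyphosphoryl)-5-[(2R,3R)-2-methyl-3-[(3Z)-3-methyloct-3-en-6-yn-1-yl]oxiran-2-yl]-3-(2-oxoethyl)pentanoate
Conditions: (R)-α,α-diphenylprolinol trimethylsilyl ether (10 mol%), CH2Cl2, rt
Reagents that add atoms: none
Why: Iminium-ion organocatalytic Michael addition (Jørgensen–Hayashi catalyst): the R catalyst shields one face of the E,s-trans iminium ion so that the phosphonoacetate adds to the other face of the β-carbon and sets C1 as S; the phosphonate-bearing carbon forms as both epimers and is flattened in step 10.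

Step 9
Reactants: 15 methyl (3S)-2-(dimethoxyphosphoryl)-5-[(2R,3R)-2-methyl-3-[(3Z)-3-methyloct-3-en-6-yn-1-yl]oxiran-2-yl]-3-(2-oxoethyl)pentanoate
Product: 16 methyl 2-(dimethoxyphosphoryl)-2-[(1S,3R,4E,7Z,11R,12R)-11,12-epoxy-4,8,12-trimethyl-3-(triethylsilyloxy)cyclotetradeca-4,7-dien-1-yl]acetate
Conditions: Ni(COD)2 (20 mol%), IMes (1,3-dimesitylimidazol-2-ylidene, 20 mol%), Et3SiH (3 equiv), THF, 5 mM, slow addition, rt
Reagents that add atoms: triethylsilane, `CC[SiH](CC)CC`
Why: Nickel-catalysed reductive alkyne–aldehyde macrocyclization: oxidative cyclization on zerovalent nickel gives an oxanickelacycle that the silane cleaves, so H and C3 add syn across the alkyne (4E olefin), the small carbene ligand directs C–C bond formation to the methyl-bearing alkyne carbon (14-membered ring, endocyclic olefin), the C3 carbinol is set by the resident C1 centre in the macrocyclic transition state (3R expected, see fallback), and the C3 oxygen emerges as its triethylsilyl ether.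

Step 10
Reactants: 16 methyl 2-(dimethoxyphosphoryl)-2-[(1S,3R,4E,7Z,11R,12R)-11,12-epoxy-4,8,12-trimethyl-3-(triethylsilyloxy)cyclotetradeca-4,7-dien-1-yl]acetate
Product: 18 2-[(1S,3R,4E,7Z,11R,12R)-11,12-epoxy-4,8,12-trimethyl-3-(triethylsilyloxy)cyclotetradeca-4,7-dien-1-yl]prop-2-enoic acid, via methyl acrylate ester 17 (not isolated)
Conditions: K2CO3, 37% aq. CH2O, THF, rt; then LiOH, THF–H2O, rt; H3PO4 to pH 4, 0 °C
Reagents that add atoms: formaldehyde, `C=O`; lithium hydroxide, `[Li+].[OH-]`
Why: Horner–Wadsworth–Emmons methylenation of the phosphonoacetate with formaldehyde installs the exocyclic methylene and removes the epimeric carbon, and saponification in the same pot frees the acrylic acid while epoxide and silyl ether survive the mild base.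

Step 11
Reactants: 18 2-[(1S,3R,4E,7Z,11R,12R)-11,12-epoxy-4,8,12-trimethyl-3-(triethylsilyloxy)cyclotetradeca-4,7-dien-1-yl]prop-2-enoic acid
Product: 19 (1S,3R,4E,7Z,11R,12S)-11-acetoxy-3-(triethylsilyloxy)cembra-4,7,15(17)-trien-16,12-olide
Conditions: (salen)Co(OTs) {[N,N′-bis(3,5-di-tert-butylsalicylidene)cyclohexane-1,2-diaminato]cobalt tosylate, 5 mol%}, Ac2O (3 equiv), 4 Å sieves, CH2Cl2, 0 °C to rt
Reagents that add atoms: acetic anhydride, `CC(=O)OC(C)=O`
Why: Proposed new method: cobalt–salen-catalysed transannular acyloxy-lactonization of an epoxy acid, in which the trivalent cobalt centre binds the substrate carboxylate while a second cobalt centre activates the epoxide, the tethered carboxylate attacks the tertiary carbon C12 in a 7-exo sense (favoured over 8-endo attack at C11) anti to the breaking C–O bond so that C12 is inverted (12R to 12S) and C11 keeps its configuration, and the resulting cobalt C11-alkoxide is acetylated by Ac2O, which regenerates cobalt acetate and keeps the conditions neutral enough for the silyl ether; the closest known reaction types are the (salen)Co-catalysed ring opening of epoxides by carboxylic acids, the Brønsted acid-catalysed lactonization of epoxy acids and the Lewis acid-catalysed addition of anhydrides to epoxides.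

Step 12
Reactants: 19 (1S,3R,4E,7Z,11R,12S)-11-acetoxy-3-(triethylsilyloxy)cembra-4,7,15(17)-trien-16,12-olide
Product: 20 (1S,3R,4E,7Z,11R,12S)-11-acetoxy-3-hydroxycembra-4,7,15(17)-trien-16,12-olide (CNP0130972.7)
Conditions: HF·pyridine, THF–pyridine, 0 °C
Reagents that add atoms: none
Why: Fluoride-mediated cleavage of the allylic triethylsilyl ether under buffered conditions leaves the acetate, the α-methylene lactone and the skipped diene intact and gives the target.

**Compound list**

1 | nerol, (2Z)-3,7-dimethylocta-2,6-dien-1-ol | `CC(C)=CCC/C(C)=C\CO` | starting material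
2 | neryl bromide, (2Z)-1-bromo-3,7-dimethylocta-2,6-diene | `CC(C)=CCC/C(C)=C\CBr` | intermediate
3 | 1-propynylmagnesium bromide | `CC#C[Mg]Br` | starting material
4 | (5Z)-6,10-dimethylundeca-5,9-dien-2-yne | `CC#CC/C=C(C)\CCC=C(C)C` | intermediate
5 | rac-2,2-dimethyl-3-[(3Z)-3-methyloct-3-en-6-yn-1-yl]oxirane | `CC#CC/C=C(C)\CCC1OC1(C)C` | intermediate
6 | rac-(6Z)-2,6-dimethylundeca-1,6-dien-9-yn-3-ol | `C=C(C)C(O)CC/C(C)=C\CC#CC` | intermediate
7 | triethyl orthoacetate | `CCOC(C)(OCC)OCC` | starting material
8 | mixed ketene acetal, (6Z)-3-[(1-ethoxyethenyl)oxy]-2,6-dimethylundeca-1,6-dien-9-yne | `C=C(OCC)OC(C(C)=C)CC/C(C)=C\CC#CC` | intermediate (not isolated)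
9 | ethyl (4E,8Z)-4,8-dimethyltrideca-4,8-dien-11-ynoate | `CCOC(=O)CC/C(C)=C/CC/C(C)=C\CC#CC` | intermediate
10 | ethyl 3-[(2R,3R)-2-methyl-3-[(3Z)-3-methyloct-3-en-6-yn-1-yl]oxiran-2-yl]propanoate | `CCOC(=O)CC[C@@]1(C)O[C@@H]1CC/C(C)=C\CC#CC` | intermediate
11 | (triphenylphosphoranylidene)acetaldehyde | `O=CC=P(c1ccccc1)(c1ccccc1)c1ccccc1` | starting material
12 | 3-[(2R,3R)-2-methyl-3-[(3Z)-3-methyloct-3-en-6-yn-1-yl]oxiran-2-yl]propanal | `O=CCC[C@@]1(C)O[C@@H]1CC/C(C)=C\CC#CC` | intermediate (not isolated)
13 | (2E)-5-[(2R,3R)-2-methyl-3-[(3Z)-3-methyloct-3-en-6-yn-1-yl]oxiran-2-yl]pent-2-enal | `O=C/C=C/CC[C@@]1(C)O[C@@H]1CC/C(C)=C\CC#CC` | intermediate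
14 | trimethyl phosphonoacetate | `COC(=O)CP(=O)(OC)OC` | starting material
15 | methyl (3S)-2-(dimethoxyphosphoryl)-5-[(2R,3R)-2-methyl-3-[(3Z)-3-methyloct-3-en-6-yn-1-yl]oxiran-2-yl]-3-(2-oxoethyl)pentanoate, both C2 epimers | `O=CC[C@@H](C(P(=O)(OC)OC)C(=O)OC)CC[C@@]1(C)O[C@@H]1CC/C(C)=C\CC#CC` | intermediate
16 | methyl 2-(dimethoxyphosphoryl)-2-[(1S,3R,4E,7Z,11R,12R)-11,12-epoxy-4,8,12-trimethyl-3-(triethylsilyloxy)cyclotetradeca-4,7-dien-1-yl]acetate, both epimers at the phosphonate carbon | `[C@@]12(C)CC[C@H](C(P(=O)(OC)OC)C(=O)OC)C[C@@H](O[Si](CC)(CC)CC)/C(C)=C/C/C=C(/C)CC[C@H]1O2` | intermediate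
17 | methyl 2-[(1S,3R,4E,7Z,11R,12R)-11,12-epoxy-4,8,12-trimethyl-3-(triethylsilyloxy)cyclotetradeca-4,7-dien-1-yl]prop-2-enoate | `[C@@]12(C)CC[C@H](C(=C)C(=O)OC)C[C@@H](O[Si](CC)(CC)CC)/C(C)=C/C/C=C(/C)CC[C@H]1O2` | intermediate (not isolated)
18 | 2-[(1S,3R,4E,7Z,11R,12R)-11,12-epoxy-4,8,12-trimethyl-3-(triethylsilyloxy)cyclotetradeca-4,7-dien-1-yl]prop-2-enoic acid | `[C@@]12(C)CC[C@H](C(=C)C(=O)O)C[C@@H](O[Si](CC)(CC)CC)/C(C)=C/C/C=C(/C)CC[C@H]1O2` | intermediate
19 | (1S,3R,4E,7Z,11R,12S)-11-acetoxy-3-(triethylsilyloxy)cembra-4,7,15(17)-trien-16,12-olide | `C=C1C(=O)O[C@@]2(C)CC[C@H]1C[C@@H](O[Si](CC)(CC)CC)/C(C)=C/C/C=C(/C)CC[C@H]2OC(C)=O` | intermediate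
20 | (1S,3R,4E,7Z,11R,12S)-11-acetoxy-3-hydroxycembra-4,7,15(17)-trien-16,12-olide, CNP0130972.7 | `C=C1C(=O)O[C@@]2(C)CC[C@H]1C[C@@H](O)/C(C)=C/C/C=C(/C)CC[C@H]2OC(C)=O` | target

**Step count and risks**

Total steps: 12. Longest linear sequence: 12 steps (nerol 1 to target 20). The only protecting group is the silyl ether, which the cyclization reductant installs in step 9 and which comes off in the last step.

The three steps most likely to fail:

1. Step 11, the new acyloxy-lactonization: the cobalt catalyst may not activate the trisubstituted epoxide enough, or acetate may compete with the tethered carboxylate. The fallback uses known chemistry, sets out from 18 and returns at 19. 18 is treated with camphorsulfonic acid (10 mol%) in CH2Cl2 at 0 °C, the classical Brønsted acid-catalysed epoxy acid lactonization (7-exo attack at the tertiary carbon with inversion), to give the hydroxy lactone F1. F1 is then acetylated in a separate operation with Ac2O, DMAP and pyridine to give 19.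

2. Step 9, the macrocyclization: the ratio of C3 epimers is the main uncertainty, ahead of regiochemistry, which the ligand size controls. The fallback sets C3 by reagent control instead of by the ring closure; it sets out from 16 (as the C3 epimer mixture) and returns at 16. HF·pyridine frees the allylic alcohols F2, Dess–Martin periodinane oxidizes them to the single macrocyclic enone F3, and Corey–Bakshi–Shibata reduction with (S)-2-methyl-CBS-oxazaborolidine and catecholborane at −78 °C gives the 3R alcohol F4 (the alkenyl group acts as the large substituent). Et3SiCl and imidazole then return 16.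

3. Step 3, the site-selective epoxidation of the terminal olefin with no catalyst bias to help (step 6 has the Shi catalyst's preference for E olefins as a second lever). The fallback replaces direct peracid epoxidation by the two-stage bromohydrin route; it sets out from 4 and returns at 5. NBS in aqueous THF at 0 °C, where the folded chain exposes only the terminal olefin, gives the bromohydrin F5, and K2CO3 in MeOH closes it to 5.

**Further compounds**

F1 | step 11 | (1S,3R,4E,7Z,11R,12S)-11-hydroxy-3-(triethylsilyloxy)cembra-4,7,15(17)-trien-16,12-olide | `C=C1C(=O)O[C@@]2(C)CC[C@H]1C[C@@H](O[Si](CC)(CC)CC)/C(C)=C/C/C=C(/C)CC[C@H]2O`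
F2 | step 9 | methyl 2-(dimethoxyphosphoryl)-2-[(1S,4E,7Z,11R,12R)-11,12-epoxy-3-hydroxy-4,8,12-trimethylcyclotetradeca-4,7-dien-1-yl]acetate, 3R/3S mixture | `[C@@]12(C)CC[C@H](C(P(=O)(OC)OC)C(=O)OC)CC(O)/C(C)=C/C/C=C(/C)CC[C@H]1O2`
F3 | step 9 | methyl 2-(dimethoxyphosphoryl)-2-[(1S,4E,7Z,11R,12R)-11,12-epoxy-4,8,12-trimethyl-3-oxocyclotetradeca-4,7-dien-1-yl]acetate | `[C@@]12(C)CC[C@H](C(P(=O)(OC)OC)C(=O)OC)CC(=O)/C(C)=C/C/C=C(/C)CC[C@H]1O2`
F4 | step 9 | methyl 2-(dimethoxyphosphoryl)-2-[(1S,3R,4E,7Z,11R,12R)-11,12-epoxy-3-hydroxy-4,8,12-trimethylcyclotetradeca-4,7-dien-1-yl]acetate | `[C@@]12(C)CC[C@H](C(P(=O)(OC)OC)C(=O)OC)C[C@@H](O)/C(C)=C/C/C=C(/C)CC[C@H]1O2`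
F5 | step 3 | rac-(6Z)-3-bromo-2,6-dimethylundec-6-en-9-yn-2-ol | `CC#CC/C=C(C)\CCC(Br)C(C)(C)O`
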